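**Retrosynthetic overview**
- The target comes from an all-trans 2-aryl-3-(acetoxymethyl)-4-aroyl-oxolane by reagent-controlled ketone reduction, O-acetylation and selective release of the phenol from its acetate.
- That keto-oxolane comes from a 1-aroyl-4-aryl-3-oxabicyclo[3.1.0]hexane by homo-conjugate opening at the cyclopropane CH2 (iodide, then acetate); the ketone α-centre settles trans.
- The bicycle comes from a chiral allyl propargyl ether (1,6-enyne) by gold-catalysed oxidative cycloisomerisation, which closes the oxolane and the cyclopropane together. This is the only ring-forming event: the oxolane is kept, the cyclopropane is opened one step later.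
- The enyne comes from racemic 1-(4-acetoxyphenyl)allyl alcohol and 3-(4-methoxyphenyl)propargyl alcohol by iridium-catalysed enantioconvergent etherification; the allyl alcohol comes from 4-acetoxybenzaldehyde and vinylmagnesium bromide.
- Stereocontrol: the aryl-bearing carbon by the Ir catalyst, the CH2OAc-bearing carbon by anti cyclopropanation, the next ring carbon by equilibration, the carbinol by CBS reduction; the phenolic acetate is the only protecting group.

One calibration run settles which enantiomer of the P,olefin ligand is used in step 2. All three starting materials are catalogue chemicals.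

**Step 1**
Reactants: 1 4-formylphenyl acetate; 2 vinylmagnesium bromide
Product: 3 4-(1-hydroxyprop-2-en-1-yl)phenyl acetate (racemic)
Conditions: CH2=CHMgBr (1.05 equiv), THF, −78 °C, 30 min; cold quench with sat. aq. NH4Cl
Reagents that add atoms: vinylmagnesium bromide, C=C[Mg]Br
Why: Grignard 1,2-addition is chemoselective for the aldehyde over the much less electrophilic aryl acetate at −78 °C with one equivalent and a cold quench; the carbinol is left racemic because the next step is enantioconvergent.

**Step 2**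
Reactants: 3 4-(1-hydroxyprop-2-en-1-yl)phenyl acetate (racemic); 4 3-(4-methoxyphenyl)prop-2-yn-1-ol
Product: 5 4-[(1R)-1-{[3-(4-methoxyphenyl)prop-2-yn-1-yl]oxy}prop-2-en-1-yl]phenyl acetate
Conditions: [Ir(cod)Cl]2 (3 mol%), BINOL dibenzo[b,f]azepine phosphoramidite (Carreira-type P,olefin ligand, 12 mol%, enantiomer giving the (R)-ether), diphenyl phosphate (10 mol%), 4 (2 equiv), ClCH2CH2Cl, rt
Reagents that add atoms: 3-(4-methoxyphenyl)prop-2-yn-1-ol (compound 4), COc1ccc(C#CCO)cc1
Why: Iridium-catalysed enantioconvergent allylic etherification of a racemic branched allylic alcohol: acid-assisted ionisation gives an η3-allyl iridium complex in the chiral ligand pocket, and the primary alcohol attacks the substituted terminus on one face, which sets the (R) centre and the branched regiochemistry under acidic conditions that the aryl acetate tolerates.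

**Step 3**
Reactants: 5 4-[(1R)-1-{[3-(4-methoxyphenyl)prop-2-yn-1-yl]oxy}prop-2-en-1-yl]phenyl acetate
Product: 6 4-[(1R,2R,5R)-5-(4-methoxybenzoyl)-3-oxabicyclo[3.1.0]hexan-2-yl]phenyl acetate
Conditions: (IPr)Au(NTf2) (5 mol%; IPr = 1,3-bis(2,6-diisopropylphenyl)imidazol-2-ylidene), Ph2SO (3 equiv), CH2Cl2, 0 °C to rt
Reagents that add atoms: diphenyl sulfoxide, O=S(c1ccccc1)c1ccccc1
Why: Gold-catalysed oxidative cycloisomerisation of a 1,6-enyne: 5-exo-dig attack of the vinyl group on the gold-activated aryl alkyne gives an aryl-stabilised cyclopropyl gold carbene (oxolane and cyclopropane formed together) that Ph2SO oxidises to the aryl ketone; the alkene adds on the face anti to the allylic aryl group (the usual trans preference of a substituent next to the alkene in 5-exo closures), which sets the ring-fusion CH, and the quaternary ring-fusion carbon follows because the three-membered ring can only be cis-fused.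

**Step 4**
Reactants: 6 4-[(1R,2R,5R)-5-(4-methoxybenzoyl)-3-oxabicyclo[3.1.0]hexan-2-yl]phenyl acetate
Product: 9 [(2R,3S,4R)-2-(4-acetoxyphenyl)-4-(4-methoxybenzoyl)oxolan-3-yl]methyl acetate, via iodo silyl enol ether 7 (not isolated), via iodo ketone 8 (not isolated)
Conditions: Me3SiI (1.2 equiv), CH2Cl2, −78 to −30 °C; then AcOH/H2O, KOAc (6 equiv), DMF, 50 °C
Reagents that add atoms: potassium acetate, CC(=O)[O-].[K+]
Why: Homo-conjugate (homo-Michael) opening of the O-silylated aryl cyclopropyl ketone by iodide at the unhindered cyclopropane CH2, hydrolysis of the silyl enol ether, then SN2 displacement of the primary iodide by acetate in a buffer too weakly basic to re-close the cyclopropane; the new C–H centre α to the ketone equilibrates by enolisation to the all-trans oxolane, while the two other ring centres are not touched.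

**Step 5**
Reactants: 9 [(2R,3S,4R)-2-(4-acetoxyphenyl)-4-(4-methoxybenzoyl)oxolan-3-yl]methyl acetate
Product: 10 [(2R,3S,4R)-2-(4-acetoxyphenyl)-4-[(S)-hydroxy(4-methoxyphenyl)methyl]oxolan-3-yl]methyl acetate
Conditions: 2-methyl-CBS-oxazaborolidine (0.5 equiv, the enantiomer that delivers the (S)-carbinol), BH3·SMe2 (1.0 equiv), THF, −20 to 0 °C; MeOH quench
Reagents that add atoms: none
Why: Corey–Bakshi–Shibata reduction under reagent control: with the anisyl group as the large substituent the appropriate oxazaborolidine enantiomer delivers hydride to the face that gives the (S)-carbinol, and neither acetate nor the α-centre is affected by the short, base-free borane exposure.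

**Step 6**
Reactants: 10 [(2R,3S,4R)-2-(4-acetoxyphenyl)-4-[(S)-hydroxy(4-methoxyphenyl)methyl]oxolan-3-yl]methyl acetate
Product: 12 (S)-[(3R,4S,5R)-4-(acetoxymethyl)-5-(4-hydroxyphenyl)oxolan-3-yl](4-methoxyphenyl)methyl acetate (the target), via triacetate 11 (not isolated)
Conditions: Ac2O (1.5 equiv), pyridine, DMAP (cat.), CH2Cl2, 0 °C to rt; then pyrrolidine (5 equiv), 0 °C, 30 min
Reagents that add atoms: acetic anhydride, CC(=O)OC(C)=O
Why: DMAP-catalysed acetylation of the secondary benzylic alcohol, then chemoselective aminolysis of the aryl acetate in the same flask (a phenyl ester is far more electrophilic than the two alkyl acetates), which frees the phenol without touching a stereocentre.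

**Compound list**
1 | 4-formylphenyl acetate | CC(=O)Oc1ccc(C=O)cc1 | starting material
2 | vinylmagnesium bromide | C=C[Mg]Br | starting material
3 | 4-(1-hydroxyprop-2-en-1-yl)phenyl acetate (racemic) | CC(=O)Oc1ccc(C(O)C=C)cc1 | intermediate
4 | 3-(4-methoxyphenyl)prop-2-yn-1-ol | COc1ccc(C#CCO)cc1 | starting material
5 | 4-[(1R)-1-{[3-(4-methoxyphenyl)prop-2-yn-1-yl]oxy}prop-2-en-1-yl]phenyl acetate | C=C[C@@H](OCC#Cc1ccc(OC)cc1)c1ccc(OC(C)=O)cc1 | intermediate
6 | 4-[(1R,2R,5R)-5-(4-methoxybenzoyl)-3-oxabicyclo[3.1.0]hexan-2-yl]phenyl acetate | COc1ccc(cc1)C(=O)[C@]12C[C@H]1[C@H](c1ccc(OC(C)=O)cc1)OC2 | intermediate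
7 | 4-[(2R,3R)-3-(iodomethyl)-4-{(4-methoxyphenyl)[(trimethylsilyl)oxy]methylidene}oxolan-2-yl]phenyl acetate (iodo silyl enol ether) | COc1ccc(cc1)C(O[Si](C)(C)C)=C1CO[C@@H](c2ccc(OC(C)=O)cc2)[C@@H]1CI | intermediate
8 | 4-[(2R,3R)-3-(iodomethyl)-4-(4-methoxybenzoyl)oxolan-2-yl]phenyl acetate (iodo ketone, C-4 epimers) | COc1ccc(cc1)C(=O)C1CO[C@@H](c2ccc(OC(C)=O)cc2)[C@@H]1CI | intermediate
9 | [(2R,3S,4R)-2-(4-acetoxyphenyl)-4-(4-methoxybenzoyl)oxolan-3-yl]methyl acetate | COc1ccc(cc1)C(=O)[C@H]1CO[C@@H](c2ccc(OC(C)=O)cc2)[C@@H]1COC(C)=O | intermediate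
10 | [(2R,3S,4R)-2-(4-acetoxyphenyl)-4-[(S)-hydroxy(4-methoxyphenyl)methyl]oxolan-3-yl]methyl acetate | COc1ccc(cc1)[C@@H](O)[C@H]1CO[C@@H](c2ccc(OC(C)=O)cc2)[C@@H]1COC(C)=O | intermediate
11 | (S)-[(3R,4S,5R)-5-(4-acetoxyphenyl)-4-(acetoxymethyl)oxolan-3-yl](4-methoxyphenyl)methyl acetate (triacetate) | COc1ccc(cc1)[C@@H](OC(C)=O)[C@H]1CO[C@@H](c2ccc(OC(C)=O)cc2)[C@@H]1COC(C)=O | intermediate
12 | (S)-[(3R,4S,5R)-4-(acetoxymethyl)-5-(4-hydroxyphenyl)oxolan-3-yl](4-methoxyphenyl)methyl acetate | COc1ccc([C@@H](OC(C)=O)[C@H]2CO[C@@H](c3ccc(O)cc3)[C@@H]2COC(C)=O)cc1 | target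

**Step count and risks**
Total steps: 6. Longest linear sequence: 6 (compound 4 is bought).

Steps most likely to fail:

Step 3 (key cyclisation). The cyclopropyl gold carbene of an aryl alkyne can instead close onto its own aryl ring (formal [4+2]), the ether tether can favour 6-endo closure, and the facial selectivity anti to the aryl group is predicted, not measured. Fallback, setting out from 5: Brønsted-acid hydration of the anisyl alkyne (TsOH·H2O, aqueous EtOH, 50 °C) gives 4-[(1R)-1-[3-(4-methoxyphenyl)-3-oxopropoxy]prop-2-en-1-yl]phenyl acetate F1. α-Bromination (PhNMe3Br3, THF) gives 4-[(1R)-1-[2-bromo-3-(4-methoxyphenyl)-3-oxopropoxy]prop-2-en-1-yl]phenyl acetate F2. Copper-catalysed atom-transfer radical cyclisation (CuBr, tris(2-pyridylmethyl)amine, ClCH2CH2Cl, 80 °C) closes the oxolane by 5-exo attack anti to the aryl group and leaves bromine on the exocyclic CH2, giving 4-[(2R,3R)-3-(bromomethyl)-4-(4-methoxybenzoyl)oxolan-2-yl]phenyl acetate F3. KOAc in DMF displaces bromide and equilibrates the ketone α-centre, which comes back to the route at 9.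

Step 4 (cyclopropane opening). Me3SiI may also cleave the benzylic oxolane C–O bond, and the iodo ketone can re-close to 6 if the medium becomes basic. Fallback, setting out from 6: zerovalent-nickel-catalysed borylative C–C cleavage (Ni(cod)2, IMes, B2pin2, toluene) gives 4-[(2R,3R)-4-(4-methoxybenzoyl)-3-[(4,4,5,5-tetramethyl-1,3,2-dioxaborolan-2-yl)methyl]oxolan-2-yl]phenyl acetate F4. NaBO3·4H2O in THF/H2O oxidises C–B to C–OH and also removes the phenolic acetate, giving (4-methoxyphenyl)[(4S,5R)-4-(hydroxymethyl)-5-(4-hydroxyphenyl)oxolan-3-yl]methanone F5. Ac2O/pyridine acetylates both hydroxyls and the α-centre equilibrates, which comes back to the route at 9.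

Step 5 (carbinol configuration). The α-branched, electron-rich ketone is a slow CBS substrate and the required catalyst may be the mismatched pairing with the ring stereocentres. Fallback, setting out from 9: the other catalyst enantiomer under the same conditions gives the epimeric carbinol [(2R,3S,4R)-2-(4-acetoxyphenyl)-4-[(R)-hydroxy(4-methoxyphenyl)methyl]oxolan-3-yl]methyl acetate F6. Mitsunobu esterification with acetic acid (PPh3, DIAD, AcOH, toluene, 0 °C) inverts the carbinol centre and gives the triacetate, which comes back to the route at 11; the pyrrolidine stage of step 6 then gives 12.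

**Further compounds**
F1 | step 3 | 4-[(1R)-1-[3-(4-methoxyphenyl)-3-oxopropoxy]prop-2-en-1-yl]phenyl acetate | C=C[C@@H](OCCC(=O)c1ccc(OC)cc1)c1ccc(OC(C)=O)cc1
F2 | step 3 | 4-[(1R)-1-[2-bromo-3-(4-methoxyphenyl)-3-oxopropoxy]prop-2-en-1-yl]phenyl acetate | C=C[C@@H](OCC(Br)C(=O)c1ccc(OC)cc1)c1ccc(OC(C)=O)cc1
F3 | step 3 | 4-[(2R,3R)-3-(bromomethyl)-4-(4-methoxybenzoyl)oxolan-2-yl]phenyl acetate | COc1ccc(cc1)C(=O)C1CO[C@@H](c2ccc(OC(C)=O)cc2)[C@@H]1CBr
F4 | step 4 | 4-[(2R,3R)-4-(4-methoxybenzoyl)-3-[(4,4,5,5-tetramethyl-1,3,2-dioxaborolan-2-yl)methyl]oxolan-2-yl]phenyl acetate | COc1ccc(cc1)C(=O)C1CO[C@@H](c2ccc(OC(C)=O)cc2)[C@@H]1CB1OC(C)(C)C(C)(C)O1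
F5 | step 4 | (4-methoxyphenyl)[(4S,5R)-4-(hydroxymethyl)-5-(4-hydroxyphenyl)oxolan-3-yl]methanone | COc1ccc(cc1)C(=O)C1CO[C@@H](c2ccc(O)cc2)[C@@H]1CO
F6 | step 5 | [(2R,3S,4R)-2-(4-acetoxyphenyl)-4-[(R)-hydroxy(4-methoxyphenyl)methyl]oxolan-3-yl]methyl acetate | COc1ccc(cc1)[C@H](O)[C@H]1CO[C@@H](c2ccc(OC(C)=O)cc2)[C@@H]1COC(C)=O
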